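Numbering (drimane): ring A = C1–C5 and C10 (C3 ketone, C4 = C(CH3)2); ring B = C5–C10 (C7=C8, C12 = CH3 on C8); C11 = OCH2 on C9; β = the face of the C10 methyl group.
The aryl ether bond C11–O (Mitsunobu) and the C9–C11 bond (methylenation, hydroboration) lead back to the cis-fused 8-methyl-7-silyl-7-en-9-one 11.
Ring B of 11 is cut at C6–C7 and C8–C9. Taking out C7=C8(CH3) as 1-(trimethylsilyl)propyne leaves cyclobutanone 9 (C5–C6–C9(=O)–C10); in the forward direction the alkyne is inserted into the C6–C9 bond under nickel catalysis.
Enabling feature: in ring B the C7=C8 double bond is flanked by the C6 methylene and by C9, and these two carbons sit cis on the adjacent ring-A atoms C5 (H) and C10 (CH3). This is the 1,4-pattern of a strained cis-bicyclo[4.2.0]octanone, whose only unhindered acyl–carbon bond is C9–C6.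
9 (ring A and the four-membered ring together) comes from the acyclic keto amide 6 by an auxiliary-controlled keteniminium–olefin [2+2]. Ring order: ring A with the cyclobutane, then ring B; the coumarin is attached last.

Key step: step 4

Remark 1: the auxiliary enantiomer is chosen to block (quadrant model) the approach that would give the enantiomer of 9; both antipodes of the amine are equally available.
Remark 2: 1 is used as the racemate, because its stereocentre becomes sp2 in 7.

Step 1
Reactants: 1 2-methylglutaric anhydride; 2 prenylmagnesium chloride
Product: 3 2,6,6-trimethyl-5-oxooct-7-enoic acid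
Conditions: 2 added to 1, THF, −78 °C; aq HCl
Reagents that add atoms: none
Why: Acylation of an allylic Grignard reagent by a cyclic anhydride, in which the prenyl reagent reacts through its γ-carbon (SE2′, six-membered transition state) to build the C(CH3)2–CH=CH2 unit, attacks the less hindered carbonyl next to CH2, and is kept from a second addition by the magnesium carboxylate and the neopentyl ketone; no lasting stereocentre is involved.

Step 2
Reactants: 3 2,6,6-trimethyl-5-oxooct-7-enoic acid; 4 trans-2,5-dimethylpyrrolidine, whichever enantiomer leads to (1R,6S)-9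
Product: 6 1-(trans-2,5-dimethylpyrrolidin-1-yl)-2,6,6-trimethyloct-7-ene-1,5-dione (epimers at C2), via acid chloride 5 (not isolated)
Conditions: (COCl)2, cat. DMF, CH2Cl2, 0 °C; then 4, Et3N, CH2Cl2, 0 °C to rt
Reagents that add atoms: oxalyl chloride, O=C(Cl)C(=O)Cl (chlorine of 5)
Why: Acid chloride formation followed by N-acylation is chosen because the hindered secondary amine needs a reactive acyl donor, and the stereocentre next to the amide carbonyl may stay a mixture because it is erased in step 3.

Step 3
Reactants: 6 keto amide
Product: 9 (1R,6S)-2,2,6-trimethylbicyclo[4.2.0]octane-3,7-dione, via keteniminium triflate 7 (not isolated), via cyclobutaniminium triflate 8 (not isolated)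
Conditions: Tf2O, 2,4,6-collidine, ClCH2CH2Cl, 0 to 80 °C; then H2O, aq NaHCO3, 60 °C
Reagents that add atoms: triflic anhydride, O=S(=O)(OS(=O)(=O)C(F)(F)F)C(F)(F)F (triflate counter-ion of 7 and 8); water, O (C7 carbonyl oxygen of 9)
Why: Intramolecular keteniminium–olefin [2+2] cycloaddition, in which O-triflation and loss of the α-proton give the strongly electrophilic 7; its central carbon bonds to the terminal CH2 and its methyl-bearing carbon to the inner vinyl carbon (ring A, helped by the gem-dimethyl effect and the absence of allylic hydrogens), the four-membered ring forces H-5 and CH3-10 to be cis, and the C2-symmetric pyrrolidine, whose methyl groups block one quadrant of approach, sets their absolute configuration before hydrolysis of 8.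

Step 4
Reactants: 9 (1R,6S)-2,2,6-trimethylbicyclo[4.2.0]octane-3,7-dione; 10 1-(trimethylsilyl)propyne
Product: 11 (4aR,8aS)-2,5,5,8a-tetramethyl-3-(trimethylsilyl)-4a,5,8,8a-tetrahydronaphthalene-1,6(4H,7H)-dione
Conditions: Ni(cod)2 (10 mol%), PCy3 (20 mol%), 10 (3 equiv), toluene, 100 °C, sealed tube
Reagents that add atoms: none
Why: Zerovalent nickel binds 10 and the strained C9 carbonyl of 9 and couples them oxidatively to a spiro oxanickelacyclopentene (C8–C9 bond), β-carbon elimination then opens the four-membered ring to a seven-membered nickelacycle, and C(sp2)–C(sp3) reductive elimination forms C6–C7 and returns the catalyst. The closest known reaction type is the nickel-catalysed intermolecular insertion of internal alkynes, silyl alkynes included, into cyclobutanones and other four-membered-ring ketones, a formal [4+2] cut-and-sew ring expansion driven by release of ring strain. Ring B is the only ring closed, and it closes by reductive elimination from the seven-membered metallacycle, so that the cyclobutanone grows by the two alkyne carbons. No stereocentre is created: the bonds at C5 and C10 are not touched, so the cis ring fusion set in step 3 passes unchanged into the decalin. Three selectivities are needed: only the strained carbonyl reacts (the C3 ketone offers no strain release); the silyl group takes the position next to nickel, so that the methyl-bearing alkyne carbon bonds to C9; and of the two acyl–carbon bonds the one to the C6 methylene is cleaved, because the alternative would put nickel on the quaternary C10. The silyl group left on C7 shields C7=C8 in step 7 and is removed in step 9.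

Step 5
Reactants: 11 silyl enedione
Product: 12 the C3 ethylene ketal of 11 (1,3-dioxolane at naphthalene C6; C9 enone free)
Conditions: HOCH2CH2OH, TsOH·H2O (cat.), benzene, reflux, Dean–Stark
Reagents that add atoms: ethylene glycol, OCCO
Why: Chemoselective acid-catalysed ketalisation, in which the saturated C3 ketone reacts while the C9 carbonyl, deactivated by conjugation and flanked by the quaternary C10 and the C8 methyl group, does not, and the electron-poor β-silyl enone resists protodesilylation.

Step 6
Reactants: 12 ketal enone
Product: 13 the 9(11)-methylene diene (C9=CH2 in place of C9=O of 12)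
Conditions: Ph3PCH3Br, KOtBu, toluene, rt to 90 °C
Reagents that add atoms: methyltriphenylphosphonium bromide, [Br-].C[P+](c1ccccc1)(c1ccccc1)c1ccccc1
Why: Wittig methylenation with the small ylide, a reaction type established for 2,6,6-trisubstituted cyclohex-2-enones, converts the only free carbonyl into the C9=C11 methylene group.

Step 7
Reactants: 13 silyl diene
Product: 15 the primary alcohol (9β-H and 9α-CH2OH; C7 silyl group and C3 ketal retained), via B-alkyl-9-BBN adduct 14 (not isolated)
Conditions: 9-BBN, THF, 65 °C; then H2O2, aq NaOH, 0 °C to rt
Reagents that add atoms: 9-borabicyclo[3.3.1]nonane, B1C2CCCC1CCC2 (boryl group of 14); hydrogen peroxide, OO (oxygen of 15)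
Why: Hydroboration–oxidation, in which boron goes to the terminal C11 of the 1,1-disubstituted alkene while the tetrasubstituted, silyl-bearing C7=C8 bond is inert, and the reagent approaches the convex face of the cis-decalin (the face of H-5 and CH3-10, ring A being folded under the other face), so that H-9 should end up cis to CH3-10 and the CH2OH group trans to it.

Step 8
Reactants: 15 primary alcohol; 16 umbelliferone (7-hydroxycoumarin)
Product: 17 the 7-coumarinyl ether of 15
Conditions: PPh3, DIAD, THF, 0 °C to 50 °C
Reagents that add atoms: none
Why: Mitsunobu etherification, in which the acidic phenol 16 displaces the activated primary C11–O bond, no stereocentre takes part, and the ketal and the vinylsilane are inert to the neutral redox conditions.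

Step 9
Reactants: 17 silyl ketal ether
Product: 18 7-{[(1R,4aS,8aS)-2,5,5,8a-tetramethyl-6-oxo-1,4,4a,5,6,7,8,8a-octahydronaphthalen-1-yl]methoxy}-2H-chromen-2-one
Conditions: CF3CO2H/H2O (9:1), CH2Cl2, 0 °C to rt
Reagents that add atoms: water, O (C3 carbonyl oxygen)
Why: Acid-mediated ipso-protodesilylation of the vinylsilane (protonation at C7 gives a tertiary C8 cation stabilised by the β-silicon effect, and loss of silicon restores C7=C8 in place) runs together with hydrolysis of the dioxolane, and none of C5, C9 and C10 is epimerisable under these conditions.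

Compound list
1 | 2-methylglutaric anhydride (racemic) | CC1CCC(=O)OC1=O | starting material
2 | prenylmagnesium chloride | CC(C)=CC[Mg]Cl | starting material
3 | 2,6,6-trimethyl-5-oxooct-7-enoic acid (racemic) | C=CC(C)(C)C(=O)CCC(C)C(=O)O | intermediate
4 | trans-2,5-dimethylpyrrolidine (one enantiomer; configuration of the auxiliary not encoded in the SMILES of 4, 6–8, F1 and F2) | CC1CCC(C)N1 | starting material
5 | 2,6,6-trimethyl-5-oxooct-7-enoyl chloride | C=CC(C)(C)C(=O)CCC(C)C(=O)Cl | intermediate
6 | 1-(trans-2,5-dimethylpyrrolidin-1-yl)-2,6,6-trimethyloct-7-ene-1,5-dione (epimers at C2) | C=CC(C)(C)C(=O)CCC(C)C(=O)N1C(C)CCC1C | intermediate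
7 | keteniminium triflate derived from 6 | C=CC(C)(C)C(=O)CCC(C)=C=[N+]1C(C)CCC1C.[O-]S(=O)(=O)C(F)(F)F | intermediate
8 | cis-fused cyclobutaniminium triflate (C7 iminium salt of 9) | CC1CCC(C)[N+]1=C1C[C@@H]2C(C)(C)C(=O)CC[C@@]21C.[O-]S(=O)(=O)C(F)(F)F | intermediate
9 | (1R,6S)-2,2,6-trimethylbicyclo[4.2.0]octane-3,7-dione (H-1 and CH3-6 cis) | O=C1C[C@@H]2C(C)(C)C(=O)CC[C@@]21C | intermediate
10 | 1-(trimethylsilyl)propyne | CC#C[Si](C)(C)C | starting material
11 | (4aR,8aS)-2,5,5,8a-tetramethyl-3-(trimethylsilyl)-4a,5,8,8a-tetrahydronaphthalene-1,6(4H,7H)-dione (cis-fused) | CC1=C([Si](C)(C)C)C[C@@H]2C(C)(C)C(=O)CC[C@]2(C)C1=O | intermediate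
12 | C3 ethylene ketal of 11 | CC1=C([Si](C)(C)C)C[C@@H]2C(C)(C)C3(OCCO3)CC[C@]2(C)C1=O | intermediate
13 | 9(11)-methylene diene from 12 | CC1=C([Si](C)(C)C)C[C@@H]2C(C)(C)C3(OCCO3)CC[C@]2(C)C1=C | intermediate
14 | B-(C11-alkyl)-9-BBN adduct of 13 (9β-H) | CC1=C([Si](C)(C)C)C[C@@H]2C(C)(C)C3(OCCO3)CC[C@]2(C)[C@@H]1CB1C2CCCC1CCC2 | intermediate
15 | C11 primary alcohol (5β-H, 9β-H, 10β-CH3; C7 silyl group, C3 ketal) | CC1=C([Si](C)(C)C)C[C@@H]2C(C)(C)C3(OCCO3)CC[C@]2(C)[C@@H]1CO | intermediate
16 | umbelliferone | Oc1ccc2ccc(=O)oc2c1 | starting material
17 | 7-coumarinyl ether of 15 | CC1=C([Si](C)(C)C)C[C@@H]2C(C)(C)C3(OCCO3)CC[C@]2(C)[C@@H]1COc1ccc2ccc(=O)oc2c1 | intermediate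
18 | 7-{[(1R,4aS,8aS)-2,5,5,8a-tetramethyl-6-oxo-1,4,4a,5,6,7,8,8a-octahydronaphthalen-1-yl]methoxy}-2H-chromen-2-one | CC1=CC[C@@H]2C(C)(C)C(=O)CC[C@]2(C)[C@@H]1COc1ccc2ccc(=O)oc2c1 | target

Total steps: 9. Longest linear sequence: 9 (1 to 18).

Steps most likely to fail

Step 4. The oxidative coupling may be too slow at a carbonyl that carries a quaternary neighbour. The alkyne may be used up by oligomerisation. β-Hydride loss from the C6–nickel bond may overtake reductive elimination. The fallback sets out from 9 and 10 and comes back at 11; it makes the same two bonds in two operations with other metals. The complex (η2-alkyne)Ti(OiPr)2, made from 10 with Ti(OiPr)4 and 2 equiv of i-PrMgCl in Et2O at −50 °C, should add through its methyl-bearing carbon to the strained carbonyl of 9. Iodinolysis of the remaining vinyl–titanium bond should then give the iodo(silyl)alkenyl cyclobutanol F5, with iodine cis to the carbinol carbon. With Pd(OAc)2, P(t-Bu)3·HBF4 and Cs2CO3 in toluene at 90 °C, zerovalent palladium should insert into the C–I bond. The palladium alkoxide should then undergo β-carbon elimination of the bond to the CH2 group, and reductive elimination should close ring B to 11. This is the ring-opening coupling of tertiary cyclobutanols run intramolecularly.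

Step 3. The oxygen of the δ-keto group may capture the keteniminium carbon. A cationic 1,2-methyl shift from the neighbouring quaternary carbon may occur if bond formation becomes stepwise. The auxiliary may discriminate the two faces too weakly. The fallback sets out from 6 and comes back at 9; it takes the ketone out of play and turns it into a second control element.
- CBS reduction of 6 ((S)-Me-CBS, BH3·SMe2, large tert-alkyl group against small CH2 group) should give the (5R)-hydroxy amide F1.
- TBSOTf and 2,6-lutidine should give the silyl ether F2.
- The same activation, cycloaddition and hydrolysis should give the silyloxy cyclobutanone F3, with the bulky silyloxy group equatorial in the chair-like folding of the tether and on the face of the two new ring bonds.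
- Aqueous HF in MeCN should give the hydroxy ketone F4, and Dess–Martin oxidation returns 9.

Step 8. Substitution at the β-branched C11 may be slow, and the activated alcohol may instead eliminate towards the allylic H-9, which would regenerate a diene. The fallback sets out from 15 and comes back at 17. It forms the oxygen–aryl bond instead of the C11–O bond, so that C11 is never activated: palladium-catalysed C–O cross-coupling of 15 with commercial 7-bromocoumarin (Pd2(dba)3, RockPhos, Cs2CO3, toluene, 90 °C). This fallback makes no compound outside the list (F0).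

Further compounds
F1 | step 3 | (5R)-1-(trans-2,5-dimethylpyrrolidin-1-yl)-5-hydroxy-2,6,6-trimethyloct-7-en-1-one | C=CC(C)(C)[C@H](O)CCC(C)C(=O)N1C(C)CCC1C
F2 | step 3 | tert-butyldimethylsilyl ether of F1 | C=CC(C)(C)[C@H](O[Si](C)(C)C(C)(C)C)CCC(C)C(=O)N1C(C)CCC1C
F3 | step 3 | (1R,3R,6S)-3-(tert-butyldimethylsilyloxy)-2,2,6-trimethylbicyclo[4.2.0]octan-7-one | O=C1C[C@@H]2C(C)(C)[C@H](O[Si](C)(C)C(C)(C)C)CC[C@@]21C
F4 | step 3 | (1R,3R,6S)-3-hydroxy-2,2,6-trimethylbicyclo[4.2.0]octan-7-one | O=C1C[C@@H]2C(C)(C)[C@H](O)CC[C@@]21C
F5 | step 4 | 7-hydroxy-7-[(Z)-1-iodo-1-(trimethylsilyl)prop-1-en-2-yl]-2,2,6-trimethylbicyclo[4.2.0]octan-3-one (ring fusion as in 9; carbinol configuration of no consequence) | C/C(=C(/I)[Si](C)(C)C)C1(O)C[C@@H]2C(C)(C)C(=O)CC[C@@]21C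
F0 | step 8 | none | none
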